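Start at late times. Between its last two readings, Friday's flask gains 0.5 percentage points of Pdt, and each reading carries a scatter of 0.5 points.

the same everywhere: Sub 0.035 M; Spx 6.1 mM (held)

|  | Rgt | temperature | remark | time |
|---|---|---|---|---|
| Friday's | 0.028 M | 25 °C | the very flask that is asked about, followed so far |  |
| Tuesday's | 0.019 M | 20 °C | run made earlier |  |
| flask | 0.0280 M | 25 °C |  | 40 h |

| run | time / h | Pdt / % |
|---|---|---|
| Friday's | 1.50 | 7.0 |
| Friday's | 5.00 | 35.5 |
| Friday's | 10.0 | 61.2 |
| Friday's | 15.0 | 72.3 |
| Friday's | 20.0 | 76.0 |
| Friday's | 25.0 | 77.1 |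
| Friday's | 30.0 | 77.6 |
| Tuesday's | 0.500 | 1.0 |
| Tuesday's | 1.00 | 1.1 |
| Tuesday's | 1.33 | 3.0 |
| Tuesday's | 2.00 | 4.6 |
| Tuesday's | 2.50 | 7.3 |
| Tuesday's | 3.00 | 9.9 |

(scatter of a reading: 0.5 percentage points)

* Pdt, in percent of the Sub first charged, at 40 h
* the option that brings most further Pdt ("none" if no option brings more than 2 percentage points) (zeta / alpha / beta / theta / none)
* Pdt present, with what was taken out counted in, in percent of the Sub first charged, after alpha
* Pdt present, with what was taken out counted in, in percent of the Sub first charged, after theta

- zeta: at 40 h raise the temperature by 10 K, then wait 12 h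
- alpha: at 40 h take out 90 % of the Pdt then present, then wait 12 h
- beta: change nothing and wait 12 h more
- theta: at 40 h add Rgt, 100 % of the amount charged, then wait 12 h

- at the start none of Rgt2 is dissolved
- Pdt that was removed still counts
- the earlier runs were read with a standard deviation of 0.5 percentage points
- reactions considered so far: Spx <-> Rgt2; Rgt2 + Int -> Pdt; Sub + Rgt -> Int
- additions bring no volume worth counting

First ask where this flask stops. Follow the steps: Sub and Rgt give Int, and Int takes Rgt2, dissolved from the held Spx, to give Pdt. So each Pdt costs one Sub and one Rgt. Spx is held, so count no charge for it. Take equal charges as the zero of the scale, a ratio of 1. Then define the ceiling, the Rgt charged as a fraction of the Sub charged: 80.0 %. This flask holds less Rgt than Sub, so Rgt is the limiting reagent.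

Next ask how near the ceiling this flask comes by 40 h. Read the gap below the ceiling: 4 points at 20.0 h, then 2.4 points at 30.0 h. Over that stretch the gap shrinks by a factor of 0.600, as read. Apply the factor once more, over the equal stretch to 40 h. My reckoning gives 78.6 %.

Then ask what can move the ceiling. Waiting, warming and removing Pdt leave the ratio as it stands. By my reckoning, each has a gap of 1.4 points to work in, which is less than the mark of 2 points. Theta takes the ratio to 1.60, past the zero of the scale. The ceiling of this flask then becomes 100 %, and Sub becomes the charge that caps it. Choose theta.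

The forecast gives 78.4 %, theta, 78.9 % after alpha and 95 % after theta, holding that “that flat stretch reflects Rgt running out, not a stalled gas step”.

Check the reckoning: this flask gives 79.5 % at 40 h, against my 78.6 %. That stands 0.50 points under the ceiling, with 0.427 % of the Rgt charge free. The best option is theta: it brings 19 points and reaches 98.2 %. Zeta brings 0.42 points, beta 0.32 points, and alpha ends at 79.9 %.

Spx ⇌ Rgt2, rate k1*(csat - [Rgt2]) (kL = 0.0360 min⁻¹); Rgt2 + Int → Pdt (k = 1.00 M⁻¹ min⁻¹, Ea = 51.0 kJ mol⁻¹); Sub + Rgt → Int (k = 0.230 M⁻¹ min⁻¹, Ea = 52.0 kJ mol⁻¹); (constants at 25 °C) Take the falling level of Rgt away, and the same run goes from 79.5 % to >99.9 %. Use the ceiling on a neighbour charged with 0.0070 M of Rgt: its ratio is 20.0 %. That neighbour gives 20.0 % after 40.0 h, with 80 % of its Sub still there.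

(The earlier runs and the new flask are calculated with made-up constants, and the scatter is random.)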